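A small charge of starting material, the amber run, shows how fast target is lost once it has formed. The highest amber reading of target is 12.6%, and later readings fall along with the starting material, as expected if starting material and target draw on one reagent, to give target and over-reacted product. Target is then made and used at rates in the ratio [starting material]/(κ[target]). In a late tail, κ is one plus the ratio of starting material to target, so the last amber reading gives 4.45 for κ, the selectivity factor, the rate constant of the second step over that of the first.

| flask | starting material | reagent in the second phase | remark | time | volume of the second phase over the first |
|---|---|---|---|---|---|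
| amber | 0.025 M | 0.055 M | run made earlier |  |  |
| teal | 0.14 M | 0.055 M | run made earlier |  |  |
| ash | 0.050 M | 0.0550 M |  | 5.0 d | 2.0 |
| oak | 0.10 M | 0.0550 M |  | 5.0 d | 2.0 |
| alder | 0.20 M | 0.0550 M |  | 5.0 d | 2.0 |

| run | time / d | target / % | starting material / % |
|---|---|---|---|
| amber | 0.250 | 4.3 | 88.8 |
| amber | 0.500 | 9.6 | 75.1 |
| amber | 0.833 | 12.6 | 61.2 |
| amber | 1.25 | 12.0 | 49.7 |
| amber | 2.00 | 10.1 | 36.3 |
| amber | 4.00 | 5.3 | 18.3 |
| teal | 0.250 | 2.4 | 90.7 |
| teal | 0.625 | 5.7 | 79.9 |
| teal | 1.25 | 8.1 | 71.1 |
| teal | 2.08 | 9.4 | 64.4 |
| teal | 2.50 | 10.9 | 62.9 |
| teal | 4.00 | 11.4 | 60.0 |

(scatter of a reading: 0.3 percentage points)

- in the second phase: reagent in the second phase; everything else is in the first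
- charges count per volume of the first phase; a concentration in a rate is the amount of a species over the volume of its own phase; every rate counts per litre of the first phase
- the earlier runs hold the two phases in the same ratio of volumes as the flask asked about
- "hardly changes" means that all values lie within two and a half points (for a concentration: within two and a half percent of the largest)

- amount of target at the end, in percent of the starting material charged for ash, oak, alder, in this order
- how the row runs (falls all the way / rises, then falls / hardly changes / falls, then rises / rises all the way)

The bench rule charges one equivalent of reagent per starting material. Its zero is the symmetric case: at κ of 1, target peaks at 36.8% of the charge after 0.896 equivalents have been used, close to the rule. At the κ read here, the same curve peaks at 14.6% target, with 64.9% starting material left, and that costs 0.557 equivalents, each over-reacted product counting two reagents. The rule therefore stops working here. The ratio of reagent to starting material is 1.10 in ash, about twice that cost, and 0.550 in oak, close to it. In alder it is 0.275, half of it. This reckoning, which counts the whole charge of reagent as used, therefore puts ash past the peak, oak on it and alder short of it, with a top near 14.6% and flanks of unknown depth.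

The forecast gives 7.5%, 11.5% and 12.5%, and says the row rises all the way, adding “the oak–alder order is uncertain”. It counts the reagent at 0.11 M, where the reckoning above counts 0.0550 M.

The flask gives 9.97%, 12.0% and 10.2%: the row hardly changes.

    starting material + reagent in the reaction phase → target (k = 4.72 /M/h)
    reagent in the reaction phase + target → over-reacted product (k = 20.8 /M/h)
    reagent in the reaction phase ⇌ reagent in the second phase, rate k3*([reagent in the reaction phase] - [reagent in the second phase]/K3) per volume of the first phase (partition coefficient = 0.740, kL = 0.0234 /h)
    starting material ⇌ dormant form (K = 0.320, k = 0.0135 /h)

In ash at 5.00 d, 37.6% starting material stands beside 9.97% target, and target is made at 0.856 of the rate at which it is used, while [starting material]/(κ[target]) with the carried κ reads 0.847; target there goes on to 8.27% by 50.0 d. The same ratio reads 0.999 in oak, where target stands at 12.0% and still at 11.9% by 50.0 d, and 1.38 in alder, where target goes from 10.2% to 10.9%.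

The data were computed with constants of no real substance.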